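(The earlier runs and the new flask are simulated from invented constants; the scatter is artificial.)

In a one-step world J goes straight to Z at rate κ[J][L], and the balance of L, the reagent charged in the smaller amount, is short: [L] stays at its charge, so [J] falls with a pseudo-first-order constant k = κ[L]. I wrote this bench note in that world.

common to all: L 0.5 mol%

| charge | J | remark | time |
|---|---|---|---|
| violet | 1 M (fed, over 2.0 h) | run made earlier; the fed solution adds 0.10 times the starting volume |  |
| Friday's | 2.0 M (fed, over 2.0 h) | the fed solution adds 0.10 times the starting volume | 3.0 h |
| Sunday's | 2.0 M | everything together at the start, the whole solution of J included, so that from the start the volume is larger by 0.10 times the starting volume | 1.5 h |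

- violet (time / h: Z / %, J / %): 0.200: 1.6, 9.3; 0.333: 2.2, 16.7; 0.500: 2.1, 23.3; 0.833: 6.2, 35.2; 1.33: 13.4, 53.8; 2.50: 34.9, 61.8

(scatter of a reading: 1 percentage point)

- charges are per starting volume, the dose included; the dosed solution carries all of it
- the numbers in the tables scatter with a standard deviation of 1 percentage point
- percentages count the whole charge, also what has not yet gone in
- no earlier run changes the charge of L; that part of a forecast is a guess

- which of the two ends with the higher amount of Z, in percent of the J charged ("neither" if they lie within 2 percentage points) (Friday's / Sunday's / neither)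
- Z at the end, in percent of the J charged, Friday's
- Z at the end, in percent of the J charged, Sunday's

Between the violet readings at 0.833 h and 1.33 h, both inside the feed, Z rose from 6.2% to 13.4% in 0.497 h while J climbed from 35.2% to 53.8%, a midpoint of 44.5%, so I read k = 0.326 h⁻¹, with the scatter of those readings. Dividing by the 0.00500 M of L gave κ, the rate constant per unit of L charged: 0.0181 M⁻¹ s⁻¹.

Friday's and Sunday's flasks each held 0.0100 M of L, twice the violet charge, so I took k = 0.651 h⁻¹. No earlier run changed L, so this proportion was a guess. Letting each portion of Friday's feed decay from its moment of entry, I expected Z at 70.8%, more than Sunday's 62.3%. The forecast stood lower than mine: Friday's, with 66% (50% to 75%) against 57% (41% to 67%), and “Friday's longer time wins even if L's order is lower”.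

    J + L ⇌ G (K = 0.0780 M⁻¹, k = 0.0270 M⁻¹ s⁻¹)
    G → Q (k = 4.90 s⁻¹)
    Q → L + Z (k = 0.0510 s⁻¹)
    2 Q ⇌ X, settled at all times (K = 200 M⁻¹)

Friday's ended at 57.8% and Sunday's at 39.5%. At 3.00 h X held 18.2% of Friday's catalyst, each X counted as two. As J fell from 64.7% to 42.0% after the feed, Friday's κ read 0.0120 M⁻¹ s⁻¹, less than the carried 0.0181 M⁻¹ s⁻¹. In the neighbouring flask with 0.50 M of J, the carried κ gave k = 0.163 h⁻¹ and so Z at 27.5%; that flask gave 29.6%, with X at 1.64% of its catalyst.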